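**Retrosynthetic overview**
- The target comes from diimide saturation of a C7≡C8 alkyne; the alkyne is kept until the end because it is the small, axial-seeking group that fixes the C3/C6 relationship.
- That alkynyl dioxane comes from a bridged bis-peroxyketal (a 2,3,7-trioxabicyclo[2.2.1]heptane, i.e. a Criegee-type ozonide) by two bridgehead substitutions: alkynyl at C6 anti to the oxygen bridge, then hydride at C3 (axial delivery; Felkin–Anh control at C2).
- The ozonide comes from an acyclic 1,4-diketone and H2O2 under a chiral Brønsted acid. The 1,2-dioxane and the oxygen-bridged second ring close together in this one operation; the bridge is dismantled afterwards.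
- The diketone comes from methyl 2-methylacetoacetate dianion plus allyl bromide, then Wacker oxidation. The cyclohexenone ring is bought in as 3-ethoxy-2-methylcyclohexenone and converted to the alkynyl partner by gem-dimethylation, Stork–Danheiser ethynylation and stannylation.

Assumption: the antipode of the chiral acid that gives the (1R,4R) bicycle in step 3 is identified by screening both antipodes, and the bicyclic peroxide is handled only as a cold, dilute solution.

**Step 1**
Reactants: 1 methyl 2-methyl-3-oxobutanoate; 2 allyl bromide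
Product: 3 methyl 2-methyl-3-oxohept-6-enoate (racemic, C2 labile)
Conditions: LiN(iPr)2 (2.1 equiv), THF, −78 → 0 °C; then 2, 0 °C; AcOH quench
Reagents that add atoms: none
Why: β-keto ester dianion alkylation – the second deprotonation creates the more reactive γ-enolate, which is allylated selectively at that carbon; no stereocentre needs control.

**Step 2**
Reactants: 3 methyl 2-methyl-3-oxohept-6-enoate
Product: 4 methyl 2-methyl-3,6-dioxoheptanoate (racemic, C2 labile)
Conditions: PdCl2 (10 mol %), CuCl (30 mol %), O2 (1 atm), DMF–H2O 7:1, rt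
Reagents that add atoms: water, O (supplies the carbonyl oxygen); dioxygen, O=O (terminal oxidant that returns the water)
Why: Tsuji–Wacker oxidation – Markovnikov attack of water on the palladium-bound terminal alkene gives the methyl ketone and leaves the β-keto ester untouched.

**Step 3**
Reactants: 4 methyl 2-methyl-3,6-dioxoheptanoate
Product: 7 methyl 2-[(1R,4R)-4-methyl-2,3,7-trioxabicyclo[2.2.1]heptan-1-yl]propanoate, via perhydrate 5 (not isolated), via dioxanediol 6 (not isolated)
Conditions: urea–H2O2 (1.3 equiv), confined chiral BINOL-derived imidodiphosphoric acid (5 mol %), 5 Å MS, CH2Cl2, −20 °C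
Reagents that add atoms: hydrogen peroxide (from its urea adduct), OO
Why: Proposed new method: a Criegee-type ozonide synthesis from a 1,4-diketone and H2O2 (perhydration, six-ring hemiperketal closure, dehydrative transannular ketalization) run under a confined chiral acid; every stereocentre before the last C–O bond is labile (C2 through the β-keto ester enol, C3 and C6 as hemiketals), so the chiral anion paired with the peroxycarbenium ion decides which bridged enantiomer closes and both bridgeheads are set together as (1R,4R), with C2 left as an inconsequential epimer mixture; the closest known reaction types are the acid- or P2O5-mediated ozonide synthesis from diketones and chiral phosphoric acid-catalysed asymmetric ketalization and peroxy-acetalization.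

**Step 4**
Reactants: 8 3-ethoxy-2-methylcyclohex-2-en-1-one
Product: 10 3-ethoxy-2,6,6-trimethylcyclohex-2-en-1-one, via monomethyl enone 9 (not isolated)
Conditions: LiN(iPr)2 (1.1 equiv), THF, −78 °C; MeI; then LiN(iPr)2 (1.2 equiv), −78 °C; MeI, → rt
Reagents that add atoms: iodomethane, CI
Why: Stork–Danheiser kinetic α′-enolate alkylation of a vinylogous ester, run twice in one pot, installs the gem-dimethyl group; the product has no stereocentre.

**Step 5**
Reactants: 10 3-ethoxy-2,6,6-trimethylcyclohex-2-en-1-one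
Product: 12 3-ethynyl-2,4,4-trimethylcyclohex-2-en-1-one, via carbinol 11 (not isolated)
Conditions: HC≡CMgBr (2 equiv), THF, 0 → 40 °C; then 2 M HCl, rt
Reagents that add atoms: ethynylmagnesium bromide, C#C[Mg]Br; water, O
Why: Stork–Danheiser transposition – 1,2-addition of the acetylide to the vinylogous ester carbonyl, then acid hydrolysis with allylic transposition, puts the alkyne on the carbon next to the quaternary centre and the ketone next to CH2.

**Step 6**
Reactants: 12 3-ethynyl-2,4,4-trimethylcyclohex-2-en-1-one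
Product: 13 2,4,4-trimethyl-3-[(tributylstannyl)ethynyl]cyclohex-2-en-1-one
Conditions: Bu3SnOMe (1.05 equiv), neat, 60 °C, 20 mbar
Reagents that add atoms: tributyltin methoxide, CCCC[Sn](CCCC)(CCCC)OC
Why: base-free stannylation of a terminal alkyne by a tin alkoxide, driven by removal of methanol, so the enolizable enone is never exposed to strong base.

**Step 7**
Reactants: 7 methyl 2-[(1R,4R)-4-methyl-2,3,7-trioxabicyclo[2.2.1]heptan-1-yl]propanoate; 13 2,4,4-trimethyl-3-[(tributylstannyl)ethynyl]cyclohex-2-en-1-one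
Product: 15 methyl 2-[(3R,6S)-3-hydroxy-6-methyl-6-[(2,6,6-trimethyl-3-oxocyclohex-1-en-1-yl)ethynyl]-1,2-dioxan-3-yl]propanoate, via silyl ketal 14 (not isolated)
Conditions: 7, TMSOTf (1.1 equiv), 2,6-di-tert-butyl-4-methylpyridine (0.2 equiv), CH2Cl2, −78 °C; then 13, −78 → −40 °C; pH 7 buffer
Reagents that add atoms: none
Why: Proposed new method: TMSOTf silylates the most basic oxygen (the ether bridge) and ionizes the C–O bond at the methyl-bearing bridgehead (the other bridgehead cation is destabilized by the β-ester), and the resulting cyclic peroxycarbenium ion is captured by ipso-substitution of the alkynylstannane; attack is axial on the half-chair and anti to the pseudoaxial C3–OSiMe3 (the 1,4-trans preference of 4-alkoxy six-membered oxocarbenium ions), so the chirality of the bicycle is copied into C6 (6S, alkyne cis to the propanoate-bearing bond); the closest known reaction types are Lewis acid allylation of ozonides and peroxyketals through peroxycarbenium ions and alkynylstannane additions to oxocarbenium ions.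

**Step 8**
Reactants: 15 methyl 2-[(3R,6S)-3-hydroxy-6-methyl-6-[(2,6,6-trimethyl-3-oxocyclohex-1-en-1-yl)ethynyl]-1,2-dioxan-3-yl]propanoate
Product: 16 methyl (2R)-2-[(3R,6S)-6-methyl-6-[(2,6,6-trimethyl-3-oxocyclohex-1-en-1-yl)ethynyl]-1,2-dioxan-3-yl]propanoate
Conditions: Et3SiH (3 equiv), TMSOTf (20 mol %), CH2Cl2, −40 → −20 °C
Reagents that add atoms: none
Why: ionic hydrogenation of a cyclic peroxy-hemiketal – hydride adds axially to the C3 peroxycarbenium ion in the half-chair that keeps the small alkynyl group axial and the methyl equatorial, which places H trans and the propanoate cis to the alkyne (3R), while C2, epimerizable through the open-chain β-keto ester tautomer, is funnelled through the Felkin–Anh transition state (ester anti to hydride) to the 2,3-anti (2R) isomer in a dynamic kinetic resolution.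

**Step 9**
Reactants: 16 methyl (2R)-2-[(3R,6S)-6-methyl-6-[(2,6,6-trimethyl-3-oxocyclohex-1-en-1-yl)ethynyl]-1,2-dioxan-3-yl]propanoate
Product: 18 diacarperoxide A, via Z-alkene 17 (not isolated)
Conditions: KO2C–N=N–CO2K (10 equiv), AcOH (20 equiv), MeOH–CH2Cl2, 0 °C → rt
Reagents that add atoms: none
Why: diimide reduction – concerted syn transfer of H2 saturates the alkyne through the Z-alkene while leaving the O–O bond and the tetrasubstituted enone untouched; no stereocentre changes (C6 becomes R only through the priority change).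

**Compound list**
1 | methyl 2-methyl-3-oxobutanoate (racemic) | COC(=O)C(C)C(C)=O | starting material
2 | allyl bromide | C=CCBr | starting material
3 | methyl 2-methyl-3-oxohept-6-enoate (racemic) | COC(=O)C(C)C(=O)CCC=C | intermediate
4 | methyl 2-methyl-3,6-dioxoheptanoate (racemic) | COC(=O)C(C)C(=O)CCC(C)=O | intermediate
5 | methyl 6-hydroperoxy-6-hydroxy-2-methyl-3-oxoheptanoate (perhydrate, all centres labile) | COC(=O)C(C)C(=O)CCC(C)(O)OO | intermediate (not isolated)
6 | methyl 2-(3,6-dihydroxy-6-methyl-1,2-dioxan-3-yl)propanoate (all centres labile) | COC(=O)C(C)C1(O)CCC(C)(O)OO1 | intermediate (not isolated)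
7 | methyl 2-[(1R,4R)-4-methyl-2,3,7-trioxabicyclo[2.2.1]heptan-1-yl]propanoate (both C2 epimers) | COC(=O)C(C)[C@]12CC[C@](C)(O1)OO2 | intermediate
8 | 3-ethoxy-2-methylcyclohex-2-en-1-one | CCOC1=C(C)C(=O)CCC1 | starting material
9 | 3-ethoxy-2,6-dimethylcyclohex-2-en-1-one (racemic) | CCOC1=C(C)C(=O)C(C)CC1 | intermediate (not isolated)
10 | 3-ethoxy-2,6,6-trimethylcyclohex-2-en-1-one | CCOC1=C(C)C(=O)C(C)(C)CC1 | intermediate
11 | 3-ethoxy-1-ethynyl-2,6,6-trimethylcyclohex-2-en-1-ol (racemic) | CCOC1=C(C)C(O)(C#C)C(C)(C)CC1 | intermediate (not isolated)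
12 | 3-ethynyl-2,4,4-trimethylcyclohex-2-en-1-one | C#CC1=C(C)C(=O)CCC1(C)C | intermediate
13 | 2,4,4-trimethyl-3-[(tributylstannyl)ethynyl]cyclohex-2-en-1-one | CCCC[Sn](CCCC)(CCCC)C#CC1=C(C)C(=O)CCC1(C)C | intermediate
14 | methyl 2-[(3S,6S)-6-methyl-6-[(2,6,6-trimethyl-3-oxocyclohex-1-en-1-yl)ethynyl]-3-(trimethylsilyloxy)-1,2-dioxan-3-yl]propanoate (C2 epimers) | COC(=O)C(C)[C@@]1(O[Si](C)(C)C)CC[C@@](C)(C#CC2=C(C)C(=O)CCC2(C)C)OO1 | intermediate (not isolated)
15 | methyl 2-[(3R,6S)-3-hydroxy-6-methyl-6-[(2,6,6-trimethyl-3-oxocyclohex-1-en-1-yl)ethynyl]-1,2-dioxan-3-yl]propanoate (C2 epimers, ring–chain tautomers) | COC(=O)C(C)[C@@]1(O)CC[C@@](C)(C#CC2=C(C)C(=O)CCC2(C)C)OO1 | intermediate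
16 | methyl (2R)-2-[(3R,6S)-6-methyl-6-[(2,6,6-trimethyl-3-oxocyclohex-1-en-1-yl)ethynyl]-1,2-dioxan-3-yl]propanoate | COC(=O)[C@H](C)[C@H]1CC[C@@](C)(C#CC2=C(C)C(=O)CCC2(C)C)OO1 | intermediate
17 | methyl (2R)-2-[(3R,6S)-6-methyl-6-[(Z)-2-(2,6,6-trimethyl-3-oxocyclohex-1-en-1-yl)ethenyl]-1,2-dioxan-3-yl]propanoate | COC(=O)[C@H](C)[C@H]1CC[C@@](C)(/C=C\C2=C(C)C(=O)CCC2(C)C)OO1 | intermediate (not isolated)
18 | diacarperoxide A, methyl (2R)-2-[(3R,6R)-6-methyl-6-[2-(2,6,6-trimethyl-3-oxocyclohex-1-en-1-yl)ethyl]-1,2-dioxan-3-yl]propanoate | COC(=O)[C@H](C)[C@H]1CC[C@@](C)(CCC2=C(C)C(=O)CCC2(C)C)OO1 | target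

**Totals and risks**
Total step count: 9. Longest linear sequence: 6 (steps 1, 2, 3, 7, 8, 9, or equally 4, 5, 6, 7, 8, 9).

Most likely to fail, first: step 3. The enantioselective double perketalization may give low ee, or the β-keto ester may divert to Baeyer–Villiger-type or oligomeric peroxides. The fallback sets out from 3 and comes back at 16. A ketoreductase-mediated dynamic kinetic reduction of 3 gives the syn alcohol methyl (2R,3S)-3-hydroxy-2-methylhept-6-enoate F1. MsCl and Et3N convert it into methyl (2R,3S)-3-(methanesulfonyloxy)-2-methylhept-6-enoate F2. Wacker oxidation (PdCl2, CuCl, O2) gives methyl (2R,3S)-3-(methanesulfonyloxy)-2-methyl-6-oxoheptanoate F3. Urea–H2O2 with Sc(OTf)3 in MeOH gives the hydroperoxy ketal methyl (2R,3S)-6-hydroperoxy-6-methoxy-3-(methanesulfonyloxy)-2-methylheptanoate F4. Cs2CO3 closes F4 by 6-exo-tet SN2 with inversion at C3 to methyl (2R)-2-[(3R)-6-methoxy-6-methyl-1,2-dioxan-3-yl]propanoate F5; E1cB loss of mesylate is the competing path. TMSOTf and 13 then give 16 directly, by axial attack cis to the equatorial C3 side chain, so steps 7 and 8 are bypassed.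

Second: step 7. The ozonide may fragment under the Lewis acid, and the enone of 13 both binds the silyl triflate and makes the alkyne a poor π-nucleophile. The fallback sets out from 7 and comes back at 18; it carries the ring without its ketone and oxidizes last. 2-Ethynyl-1,3,3-trimethylcyclohex-1-ene F6 (from β-cyclocitral and the Ohira–Bestmann reagent) is stannylated (n-BuLi, then Bu3SnCl) to tributyl[(2,6,6-trimethylcyclohex-1-en-1-yl)ethynyl]stannane F7. With 7 and TMSOTf this gives methyl 2-[(3S,6S)-6-methyl-6-[(2,6,6-trimethylcyclohex-1-en-1-yl)ethynyl]-3-(trimethylsilyloxy)-1,2-dioxan-3-yl]propanoate F8, hydrolysed on work-up to methyl 2-[(3R,6S)-3-hydroxy-6-methyl-6-[(2,6,6-trimethylcyclohex-1-en-1-yl)ethynyl]-1,2-dioxan-3-yl]propanoate F9. Et3SiH with TMSOTf gives methyl (2R)-2-[(3R,6S)-6-methyl-6-[(2,6,6-trimethylcyclohex-1-en-1-yl)ethynyl]-1,2-dioxan-3-yl]propanoate F10. Diimide reduces it through methyl (2R)-2-[(3R,6S)-6-methyl-6-[(Z)-2-(2,6,6-trimethylcyclohex-1-en-1-yl)ethenyl]-1,2-dioxan-3-yl]propanoate F11 to methyl (2R)-2-[(3R,6R)-6-methyl-6-[2-(2,6,6-trimethylcyclohex-1-en-1-yl)ethyl]-1,2-dioxan-3-yl]propanoate F12. Allylic oxidation of the ring CH2 next to the methyl-bearing alkene carbon (CrO3 with 3,5-dimethylpyrazole, CH2Cl2, −20 °C) then gives 18; site selectivity against the chain allylic CH2 is the open point.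

Third: step 8. C2 may not epimerize fast enough for the Felkin–Anh funnel, and the Lewis acid may trigger Criegee-type rearrangement. The fallback sets out from 15 and comes back at 16; it replaces kinetic control at C2 by thermodynamic recycling. The reduction is run to completion, and the unwanted epimer methyl (2S)-2-[(3R,6S)-6-methyl-6-[(2,6,6-trimethyl-3-oxocyclohex-1-en-1-yl)ethynyl]-1,2-dioxan-3-yl]propanoate F13 is separated by chromatography. F13 is re-equilibrated with Et2NH in CF3CH2OH (reversible retro-peroxy-Michael/Michael with reprotonation at C2). The alkyne-axial 3,6-relationship is the thermodynamic one, so only C2 is scrambled, and the recovered 16 is pooled.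

**Further compounds**
F1 | step 3 | methyl (2R,3S)-3-hydroxy-2-methylhept-6-enoate | COC(=O)[C@H](C)[C@@H](O)CCC=C
F2 | step 3 | methyl (2R,3S)-3-(methanesulfonyloxy)-2-methylhept-6-enoate | COC(=O)[C@H](C)[C@@H](OS(C)(=O)=O)CCC=C
F3 | step 3 | methyl (2R,3S)-3-(methanesulfonyloxy)-2-methyl-6-oxoheptanoate | COC(=O)[C@H](C)[C@@H](OS(C)(=O)=O)CCC(C)=O
F4 | step 3 | methyl (2R,3S)-6-hydroperoxy-6-methoxy-3-(methanesulfonyloxy)-2-methylheptanoate (C6 epimers) | COC(=O)[C@H](C)[C@@H](OS(C)(=O)=O)CCC(C)(OC)OO
F5 | step 3 | methyl (2R)-2-[(3R)-6-methoxy-6-methyl-1,2-dioxan-3-yl]propanoate (C6 epimers) | COC(=O)[C@H](C)[C@H]1CCC(C)(OC)OO1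
F6 | step 7 | 2-ethynyl-1,3,3-trimethylcyclohex-1-ene | C#CC1=C(C)CCCC1(C)C
F7 | step 7 | tributyl[(2,6,6-trimethylcyclohex-1-en-1-yl)ethynyl]stannane | CCCC[Sn](CCCC)(CCCC)C#CC1=C(C)CCCC1(C)C
F8 | step 7 | methyl 2-[(3S,6S)-6-methyl-6-[(2,6,6-trimethylcyclohex-1-en-1-yl)ethynyl]-3-(trimethylsilyloxy)-1,2-dioxan-3-yl]propanoate | COC(=O)C(C)[C@@]1(O[Si](C)(C)C)CC[C@@](C)(C#CC2=C(C)CCCC2(C)C)OO1
F9 | step 7 | methyl 2-[(3R,6S)-3-hydroxy-6-methyl-6-[(2,6,6-trimethylcyclohex-1-en-1-yl)ethynyl]-1,2-dioxan-3-yl]propanoate | COC(=O)C(C)[C@@]1(O)CC[C@@](C)(C#CC2=C(C)CCCC2(C)C)OO1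
F10 | step 7 | methyl (2R)-2-[(3R,6S)-6-methyl-6-[(2,6,6-trimethylcyclohex-1-en-1-yl)ethynyl]-1,2-dioxan-3-yl]propanoate | COC(=O)[C@H](C)[C@H]1CC[C@@](C)(C#CC2=C(C)CCCC2(C)C)OO1
F11 | step 7 | methyl (2R)-2-[(3R,6S)-6-methyl-6-[(Z)-2-(2,6,6-trimethylcyclohex-1-en-1-yl)ethenyl]-1,2-dioxan-3-yl]propanoate | COC(=O)[C@H](C)[C@H]1CC[C@@](C)(/C=C\C2=C(C)CCCC2(C)C)OO1
F12 | step 7 | methyl (2R)-2-[(3R,6R)-6-methyl-6-[2-(2,6,6-trimethylcyclohex-1-en-1-yl)ethyl]-1,2-dioxan-3-yl]propanoate | COC(=O)[C@H](C)[C@H]1CC[C@@](C)(CCC2=C(C)CCCC2(C)C)OO1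
F13 | step 8 | methyl (2S)-2-[(3R,6S)-6-methyl-6-[(2,6,6-trimethyl-3-oxocyclohex-1-en-1-yl)ethynyl]-1,2-dioxan-3-yl]propanoate | COC(=O)[C@@H](C)[C@H]1CC[C@@](C)(C#CC2=C(C)C(=O)CCC2(C)C)OO1
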